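## Retrosynthetic overview
1. The enyne C(sp)–C(sp2) bond is made last by Sonogashira coupling of an alkyne-terminated dioxane core with an E-vinyl iodide tail. The tail comes from dec-9-en-1-ol by oxidation and Takai olefination.
2. The C6 ketal centre is not built directly. It is relayed from C3 by acid-catalysed anomerisation in methanol (OMe axial, both carbon chains equatorial, which is 3S,6R).
3. The only ring, the 1,2-dioxane, is closed once and late at the O2–C3 bond by the new step. This is a catalytic enantioselective 6-exo-trig peroxa-Michael addition of a racemic hydroperoxyketal to its own E-enoate, and it sets C3.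
4. The hydroperoxyketal comes from chemoselective ozonolysis in methanol of a 1,1-disubstituted alkene that sits between an enoate and an alkyne.
5. The chain comes from hex-5-ynoic acid (as its Weinreb amide) and the Grignard reagent of 2-(2-bromoethyl)-1,3-dioxolane, followed by methylenation, acetal hydrolysis and a stabilised-ylide Wittig reaction.

Assumption: the (S)-tert-leucine-derived catalyst of step 7 gives the 3S sense; if a test run shows 3R, its mirror image from (R)-tert-leucine is used (it is made beforehand by Staudinger reaction of the azido-thiourea with tris(4-methoxyphenyl)phosphane and is not counted).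

## Route

Step 1
Reactants: 1 hex-5-ynoic acid
Product: 3 N-methoxy-N-methylhex-5-ynamide, via acyl imidazole 2 (not isolated)
Conditions: 1,1'-carbonyldiimidazole (1.1 equiv), CH2Cl2, rt, 1 h; then MeNH(OMe)·HCl (1.2 equiv), rt, 12 h
Reagents that add atoms: N,O-dimethylhydroxylamine hydrochloride, CNOC.Cl
Why: Acyl-imidazole activation followed by aminolysis (Weinreb amide synthesis) is high-yielding and leaves the terminal alkyne untouched.

Step 2
Reactants: 3 N-methoxy-N-methylhex-5-ynamide; 4 2-(2-bromoethyl)-1,3-dioxolane
Product: 7 1-(1,3-dioxolan-2-yl)oct-7-yn-3-one, via Grignard reagent 5 (not isolated), via tetrahedral magnesium adduct 6 (not isolated)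
Conditions: 4 (2.5 equiv), Mg turnings, THF, 20–30 °C; then 3, THF, 0 °C; sat. aq NH4Cl
Reagents that add atoms: none
Why: In this Weinreb ketone synthesis the chelated adduct 6 prevents over-addition, and the extra equivalent of 5 only deprotonates the alkyne C–H, which is restored on quench.

Step 3
Reactants: 7 1-(1,3-dioxolan-2-yl)oct-7-yn-3-one
Product: 8 2-(3-methylideneoct-7-yn-1-yl)-1,3-dioxolane
Conditions: MePPh3Br (1.5 equiv), KOt-Bu (1.4 equiv), THF, 0 °C to rt
Reagents that add atoms: methyltriphenylphosphonium bromide, C[P+](c1ccccc1)(c1ccccc1)c1ccccc1.[Br-]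
Why: Wittig methylenation of an unhindered dialkyl ketone works well here because the ylide is too weak a base to touch the alkyne C–H and the acetal is inert to base.

Step 4
Reactants: 8 2-(3-methylideneoct-7-yn-1-yl)-1,3-dioxolane
Product: 9 4-methylidenenon-8-ynal
Conditions: 1 M aq HCl–THF 1:2, rt, 8 h
Reagents that add atoms: water, O
Why: Acid-catalysed hydrolysis of an aldehyde dioxolane is fast in dilute acid at room temperature, where the 1,1-disubstituted alkene does not migrate and the alkyne does not hydrate.

Step 5
Reactants: 9 4-methylidenenon-8-ynal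
Product: 10 methyl (2E)-6-methylideneundec-2-en-10-ynoate
Conditions: Ph3P=CHCO2Me (1.2 equiv), CH2Cl2, rt, 12 h
Reagents that add atoms: methyl (triphenyl-λ5-phosphanylidene)acetate, COC(=O)C=P(c1ccccc1)(c1ccccc1)c1ccccc1
Why: Wittig olefination with a stabilised ylide gives the E-enoate (E:Z above 20:1) under neutral conditions.

Step 6
Reactants: 10 methyl (2E)-6-methylideneundec-2-en-10-ynoate
Product: 12 methyl (2E)-6-hydroperoxy-6-methoxyundec-2-en-10-ynoate (racemic at C6), via carbonyl oxide 11 (not isolated)
Conditions: O3/O2, CH2Cl2–MeOH 4:1, −78 °C, Sudan Red 7B as end-point indicator; N2 purge, no reductant, concentrate below 25 °C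
Reagents that add atoms: ozone, [O-][O+]=O; methanol, CO
Why: In this Criegee ozonolysis in a participating solvent, ozone attacks the electron-rich 1,1-disubstituted alkene far faster than the enoate or alkyne, cycloreversion gives the more substituted carbonyl oxide 11 plus formaldehyde, and methanol traps 11, so C6 is deliberately formed racemic.

Step 7
Reactants: 12 methyl (2E)-6-hydroperoxy-6-methoxyundec-2-en-10-ynoate
Product: 13 methyl 2-[(3S,6RS)-6-methoxy-6-(pent-4-yn-1-yl)-1,2-dioxan-3-yl]acetate (3S fixed; about 1:1 at C6)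
Conditions: 1-[3,5-bis(trifluoromethyl)phenyl]-3-[(2S)-3,3-dimethyl-1-{[tris(4-methoxyphenyl)-λ5-phosphanylidene]amino}butan-2-yl]thiourea (10 mol%), toluene (0.05 M), −20 °C, 48 h; filtration through silica
Reagents that add atoms: none
Why: Proposed new method: catalytic enantioselective intramolecular peroxa-Michael addition to an α,β-unsaturated ester; the iminophosphorane nitrogen fully deprotonates the OOH group (pKa about 12, some four units below an alcohol), the thiourea hydrogen-bonds to the ester carbonyl and holds the aminophosphonium peroxide ion pair, so the α-effect oxygen attacks one face of the E-enoate through a chair-like 6-exo-trig transition state and sets C3 as S under catalyst control for both enantiomers of 12 (C6 lies far from the bound ester, hence about 1:1 at C6), while the aminophosphonium N–H and unreacted OOH protonate the ester enolate faster than it can break the O–O bond (Weitz–Scheffer epoxidation), and there is no background reaction without base; the closest known reaction types are the enantioselective intramolecular oxa-Michael addition of alcohols to enoates with bifunctional iminophosphorane catalysts and the racemic secondary-amine-catalysed cyclisation of hydroperoxyketals onto enoates, and neither has been shown as an asymmetric peroxide ring closure.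

Step 8
Reactants: 13 methyl 2-[(3S,6RS)-6-methoxy-6-(pent-4-yn-1-yl)-1,2-dioxan-3-yl]acetate
Product: 15 methyl 2-[(3S,6R)-6-methoxy-6-(pent-4-yn-1-yl)-1,2-dioxan-3-yl]acetate, via peroxycarbenium ion 14 (not isolated)
Conditions: camphor-10-sulfonic acid (10 mol%), MeOH–CH2Cl2 1:4, 0 °C to rt, 4 h; NaHCO3 quench
Reagents that add atoms: methanol, CO
Why: Acid-catalysed peroxyketal exchange (anomerisation) through 14 puts C6 under thermodynamic control, and the 6R epimer (OMe axial by the anomeric effect, both carbon chains equatorial) should dominate by at least 10:1, while C3 is untouched because its C–O bond is never broken and the methyl ester exchange with methanol is degenerate.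

Step 9
Reactants: 16 dec-9-en-1-ol
Product: 17 dec-9-enal
Conditions: 2,2,6,6-tetramethylpiperidin-1-oxyl (10 mol%), PhI(OAc)2 (1.1 equiv), CH2Cl2, rt
Reagents that add atoms: none
Why: Nitroxyl/oxoammonium-catalysed alcohol oxidation stops cleanly at the aldehyde and ignores the terminal alkene.

Step 10
Reactants: 17 dec-9-enal
Product: 18 (1E)-1-iodoundeca-1,10-diene
Conditions: CrCl2 (6 equiv), CHI3 (2 equiv), 1,4-dioxane–THF 6:1, 0 °C to rt
Reagents that add atoms: iodoform, IC(I)I
Why: In the Takai olefination the gem-dichromium reagent adds to the aldehyde and eliminates to give the E-vinyl iodide (about 10:1 in dioxane–THF, with the minor Z isomer removed on AgNO3-impregnated silica), and the isolated alkene is inert.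

Step 11
Reactants: 15 methyl 2-[(3S,6R)-6-methoxy-6-(pent-4-yn-1-yl)-1,2-dioxan-3-yl]acetate; 18 (1E)-1-iodoundeca-1,10-diene
Product: 19 methyl 2-[(3S,6R)-6-[(6E)-hexadeca-6,15-dien-4-yn-1-yl]-6-methoxy-1,2-dioxan-3-yl]acetate
Conditions: Pd(PPh3)4 (5 mol%), CuI (10 mol%), i-Pr2NH (2 equiv), THF, rt, degassed, dark, 2 h
Reagents that add atoms: none
Why: Sonogashira coupling with zerovalent palladium and monovalent copper runs at room temperature with retention of the E geometry, cyclic peroxyketals of this type tolerate these catalysts and a hindered amine for the short reaction time, and neither stereocentre takes part.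

## Compound list
1 | hex-5-ynoic acid | C#CCCCC(=O)O | starting material
2 | 1-(imidazol-1-yl)hex-5-yn-1-one (acyl imidazole) | C#CCCCC(=O)n1ccnc1 | intermediate
3 | N-methoxy-N-methylhex-5-ynamide | C#CCCCC(=O)N(C)OC | intermediate
4 | 2-(2-bromoethyl)-1,3-dioxolane | BrCCC1OCCO1 | starting material
5 | [2-(1,3-dioxolan-2-yl)ethyl]magnesium bromide | Br[Mg]CCC1OCCO1 | intermediate
6 | tetrahedral magnesium adduct of 3 and 5 (alkyne end also magnesiated) | Br[Mg]C#CCCCC(O[Mg]Br)(N(C)OC)CCC1OCCO1 | intermediate
7 | 1-(1,3-dioxolan-2-yl)oct-7-yn-3-one | C#CCCCC(=O)CCC1OCCO1 | intermediate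
8 | 2-(3-methylideneoct-7-yn-1-yl)-1,3-dioxolane | C#CCCCC(=C)CCC1OCCO1 | intermediate
9 | 4-methylidenenon-8-ynal | C#CCCCC(=C)CCC=O | intermediate
10 | methyl (2E)-6-methylideneundec-2-en-10-ynoate | C#CCCCC(=C)CC/C=C/C(=O)OC | intermediate
11 | carbonyl oxide of methyl (2E)-6-oxoundec-2-en-10-ynoate | C#CCCCC(=[O+][O-])CC/C=C/C(=O)OC | intermediate
12 | methyl (2E)-6-hydroperoxy-6-methoxyundec-2-en-10-ynoate (racemic) | C#CCCCC(OC)(OO)CC/C=C/C(=O)OC | intermediate
13 | methyl 2-[(3S,6RS)-6-methoxy-6-(pent-4-yn-1-yl)-1,2-dioxan-3-yl]acetate (C6 epimer mixture) | C#CCCCC1(OC)CC[C@@H](CC(=O)OC)OO1 | intermediate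
14 | (3S)-3-(2-methoxy-2-oxoethyl)-6-(pent-4-yn-1-yl)-4,5-dihydro-3H-1,2-dioxin-1-ium (peroxycarbenium ion) | C#CCCCC1=[O+]O[C@H](CC(=O)OC)CC1 | intermediate
15 | methyl 2-[(3S,6R)-6-methoxy-6-(pent-4-yn-1-yl)-1,2-dioxan-3-yl]acetate | C#CCCC[C@]1(OC)CC[C@@H](CC(=O)OC)OO1 | intermediate
16 | dec-9-en-1-ol | C=CCCCCCCCCO | starting material
17 | dec-9-enal | C=CCCCCCCCC=O | intermediate
18 | (1E)-1-iodoundeca-1,10-diene | C=CCCCCCCC/C=C/I | intermediate
19 | methyl 2-[(3S,6R)-6-[(6E)-hexadeca-6,15-dien-4-yn-1-yl]-6-methoxy-1,2-dioxan-3-yl]acetate | C=CCCCCCCC/C=C/C#CCCC[C@]1(OC)CC[C@@H](CC(=O)OC)OO1 | target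

## Step count and risks
Total steps: 11. Longest linear sequence: 9 (steps 1–8 and 11).

**Risk at step 6 (ozonolysis to the hydroperoxyketal).**
- Failure modes: the primary ozonide may fragment the wrong way, giving ketone plus formaldehyde oxide. Over-ozonolysis of the enoate or alkyne may also cut the yield.
- Fallback: it sets out from 7, comes back at 12, and uses no ozone.
- The acetal of 7 is hydrolysed (1 M aq HCl, THF, rt) to 4-oxonon-8-ynal F1.
- The stabilised ylide Ph3P=CHCO2Me reacts only at the aldehyde to give methyl (2E)-6-oxoundec-2-en-10-ynoate F2.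
- The ketone of F2 is converted directly into 12 by Lewis-acid-catalysed methoxy-perhydrolysis (urea–hydrogen peroxide adduct, Sc(OTf)3 10 mol%, MeOH, rt).

**Risk at step 7 (proposed new step).**
- Failure modes: facial selectivity may be low for the mismatched enantiomer of 12. The enolate may collapse to the epoxide. The peroxide anion may attack the aminophosphonium centre and degrade the catalyst.
- Fallback: known chemistry only. It sets out from 9 and comes back at 15.
- Wittig reaction of 9 with (triphenyl-λ5-phosphanylidene)acetaldehyde gives (2E)-6-methylideneundec-2-en-10-ynal F3.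
- Iminium-catalysed enantioselective conjugate peroxidation of the enal follows, using 2-hydroperoxy-2-methoxypropane and (2R)-2-{diphenyl[(trimethylsilyl)oxy]methyl}pyrrolidine (10 mol%). The usual steric-shielding model assigns this enantiomer to the 3S adduct. The product is (3S)-3-[(2-methoxypropan-2-yl)peroxy]-6-methylideneundec-10-ynal F4. The ketone stays masked as the methylidene group so that no enamine side reaction can occur.
- Pinnick oxidation (NaClO2, NaH2PO4, 2-methylbut-2-ene, t-BuOH–H2O) gives (3S)-3-[(2-methoxypropan-2-yl)peroxy]-6-methylideneundec-10-ynoic acid F5.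
- Me3SiCHN2 gives methyl (3S)-3-[(2-methoxypropan-2-yl)peroxy]-6-methylideneundec-10-ynoate F6.
- Ozonolysis in CH2Cl2 at −78 °C with Me2S work-up gives methyl (3S)-3-[(2-methoxypropan-2-yl)peroxy]-6-oxoundec-10-ynoate F7.
- Camphor-10-sulfonic acid in MeOH removes the 2-methoxypropan-2-yl group to give methyl (3S)-3-hydroperoxy-6-oxoundec-10-ynoate F8.
- F8 closes to the cyclic peroxyhemiketal methyl 2-[(3S)-6-hydroxy-6-(pent-4-yn-1-yl)-1,2-dioxan-3-yl]acetate F9, which is ketalised in the same flask under thermodynamic control to 15.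

**Risk at step 11 (Sonogashira coupling on the peroxide).**
- Failure modes: monovalent copper, phosphine or the amine may cleave the O–O bond or trigger β-elimination of the peroxy ester.
- Fallback: the polarity of the coupling is reversed, and it runs without amine, copper or phosphine. It sets out from 15 and 18 and comes back at 19.
- N-iodosuccinimide with AgNO3 (10 mol%) in acetone converts 15 into methyl 2-[(3S,6R)-6-(5-iodopent-4-yn-1-yl)-6-methoxy-1,2-dioxan-3-yl]acetate F10.
- Iodide 18 is treated with t-BuLi (2 equiv, Et2O, −78 °C) to give (1E)-undeca-1,10-dien-1-yllithium F11.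
- F11 is quenched with Bu3SnCl to give tributyl[(1E)-undeca-1,10-dien-1-yl]stannane F12.
- Stille coupling of F10 with F12 (PdCl2(MeCN)2 5 mol%, DMF, rt) gives 19 with retention of the E geometry.

## Further compounds
F1 | step 6 | 4-oxonon-8-ynal | C#CCCCC(=O)CCC=O
F2 | step 6 | methyl (2E)-6-oxoundec-2-en-10-ynoate | C#CCCCC(=O)CC/C=C/C(=O)OC
F3 | step 7 | (2E)-6-methylideneundec-2-en-10-ynal | C#CCCCC(=C)CC/C=C/C=O
F4 | step 7 | (3S)-3-[(2-methoxypropan-2-yl)peroxy]-6-methylideneundec-10-ynal | C#CCCCC(=C)CC[C@@H](CC=O)OOC(C)(C)OC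
F5 | step 7 | (3S)-3-[(2-methoxypropan-2-yl)peroxy]-6-methylideneundec-10-ynoic acid | C#CCCCC(=C)CC[C@@H](CC(=O)O)OOC(C)(C)OC
F6 | step 7 | methyl (3S)-3-[(2-methoxypropan-2-yl)peroxy]-6-methylideneundec-10-ynoate | C#CCCCC(=C)CC[C@@H](CC(=O)OC)OOC(C)(C)OC
F7 | step 7 | methyl (3S)-3-[(2-methoxypropan-2-yl)peroxy]-6-oxoundec-10-ynoate | C#CCCCC(=O)CC[C@@H](CC(=O)OC)OOC(C)(C)OC
F8 | step 7 | methyl (3S)-3-hydroperoxy-6-oxoundec-10-ynoate | C#CCCCC(=O)CC[C@@H](CC(=O)OC)OO
F9 | step 7 | methyl 2-[(3S)-6-hydroxy-6-(pent-4-yn-1-yl)-1,2-dioxan-3-yl]acetate | C#CCCCC1(O)CC[C@@H](CC(=O)OC)OO1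
F10 | step 11 | methyl 2-[(3S,6R)-6-(5-iodopent-4-yn-1-yl)-6-methoxy-1,2-dioxan-3-yl]acetate | IC#CCCC[C@]1(OC)CC[C@@H](CC(=O)OC)OO1
F11 | step 11 | (1E)-undeca-1,10-dien-1-yllithium | C=CCCCCCCC/C=C/[Li]
F12 | step 11 | tributyl[(1E)-undeca-1,10-dien-1-yl]stannane | C=CCCCCCCC/C=C/[Sn](CCCC)(CCCC)CCCC
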